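## Analysis of the target

Heteroartonin A (21) is a flavone. Ring A carries hydroxyls at C5 and C7, ring C (O1, C2, C3, C4) carries a prenyl group at C3, and ring B is bonded to C2 through C1'. Ring B is pentasubstituted: 2'-OH, 3'-prenyl, 4'-OMe and 5'-OH, with C6' the only free position. There is no stereocentre, and the gem-dimethyl alkene termini raise no geometry question.

The sensitive groups are:
- the two prenyl alkenes, each next to a phenol, which cyclise or hydrate under acid;
- the 2',5'-hydroquinone, which is easily oxidised;
- the pyranone, which opens under hydroxide.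

The difficulty lies in three places. The C2–C1' bond is flanked by the C3 prenyl group and the 2'-oxygen. Ring B has five different neighbours to place. Four phenols must be told apart from one methyl ether, while two linear prenyl groups are attached.

The strategy rests on C3. It is the one ring C carbon bonded neither to oxygen nor to an arene, and it is the one that needs a carbon substituent. Removing C3 and joining C2 to C4 leaves a 2-aryl-3-oxybenzofuran that already holds O1, C2 with ring B, C4 with its oxygen, and ring A. Ring C can then be made by inserting a single halogen-bearing carbon between C2 and C4.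

## Retrosynthetic reasoning

**21 ⇒ 20.** The four O–CH2 bonds of methoxymethyl (MOM) ethers on O5, O7, O2' and O5' are cut last. This acetal survives amide bases, alkoxide and palladium catalysis, and needs no hydrogenolysis or fluoride. The forward step must remove four acetals without protonating the prenyl alkenes.

**20 ⇒ 18 + 19.** Both prenyl C–C bonds (C3–CH2 and C3'–CH2) are cut together, back to the dibromide 18 and two equivalents of boronate 19. Cutting here keeps every alkene out of the earlier steps, which matters because the ring-forming step uses a carbene. The forward reaction must couple a bromo-enone and a doubly ortho-substituted aryl bromide and deliver the linear allyl isomer at both.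

**18 ⇒ 14 + 15.** C3 is excised: the C2–C3 and C3–C4 bonds are cut and C2 is reconnected to C4. This gives the silyl enol ether 14 of a 2-arylbenzofuran-3-ol and the one-carbon unit of 15. The carbene carbon arrives already carrying bromine, so the ring is enlarged and the C3 handle installed in one operation, through 16 and 17. The silyl group is tert-butyldimethylsilyl. A smaller silyl group on this phenol-like enol would be stripped by alkoxide before the carbene could add.

**14 ⇒ 11.** The O–Si bond and the bond between the benzylic carbon and the former ester carbon are cut. Forward, a benzylic carbanion acylates the neighbouring ester and the product is trapped on oxygen, through 12 and 13. The crowded C2–C1' bond is never made by coupling; it is the ordinary aryl–CH2 bond of the ring B building block.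

**11 ⇒ 8 + 10.** The benzylic C–O bond is cut to benzyl alcohol 8 and phenol 10. A redox etherification avoids an electron-rich benzyl halide, which would ionise easily.

**10 ⇒ 9.** Two O–CH2 bonds are cut. The hydroxyl that must stay free is the one hydrogen-bonded to the ester, so 9 can be protected selectively.

**8 ⇒ 7 ⇒ 6 ⇒ 5.** The alcohol comes from aldehyde 7, and 7 from phenol 6 by acetal formation. The C3–Br bond of 6 is cut back to 5. The bromine is introduced while O2 is still a free phenol: its para position is blocked, so it directs the electrophile to the carbon between OH and OMe. Once both oxygens are protected that control is lost.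

**5 ⇒ 4 ⇒ 2 ⇒ 1.** The formyl carbon of 5 is removed to give phenol 4 (ortho-formylation forward). The phenolic C–O bond of 4 is traced through formate 3 to the aldehyde carbon of 2, and 2 to vanillin 1. Protecting the hydroxyl of 1 before the oxidative C-to-O exchange differentiates the two hydroquinone oxygens of ring B from the start. The oxygen next to OMe is masked; the other is free to direct formylation and then bromination.

## Alternatives that were turned down

**Alternative 1:** Ring B is built from a four-membered ring, cutting C1'–C2'. Heating cyclobutenone A1 would open it electrocyclically; the ketene carbon then closes onto the far alkyne carbon to give quinone A2 (Moore cyclisation).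
- For: the order of additions to the cyclobutenedione core fixes all five ring B substituents without any aromatic substitution. The 3'-prenyl group enters as a plain nucleophile instead of by coupling at a hindered halide. The acetal carbon of A2 is ready to become C2.
- Against: the step solves only ring B. A2 must still be reduced, protected and unmasked, and ring C built by a separate flavone synthesis in which C3 still lacks its prenyl group. A prenyl alkene sits beside a quinone during a thermolysis and is carried through every later step.
- Comparison: in regiochemical certainty for ring B this alternative is stronger than the phenol-directed substitutions of steps 3 and 4. The chosen route offers instead a ring C construction that delivers the C3 handle in the same step, and alkenes that appear only at the end.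

**Alternative 2:** The C2–C1' bond is cut. In ester A3 the future O2' is acylated by an acetic acid side chain on C3 of a preformed ring A/C chromone, and C1' carries bromine. Palladium-catalysed intramolecular C–H arylation at C2 would give the seven-membered lactone A4.
- For: the route is convergent and the tether fixes the regiochemistry on both partners. The two lactone carbons can later become the first two carbons of the 3-prenyl group (partial reduction, then an isopropylidene Wittig reaction), so no allyl-transfer regiochemistry arises at C3. On that point it is stronger than step 11 of the chosen route.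
- Against: A3 is an aryl ester of an acidic acetic acid and is exposed to carbonate or carboxylate bases at the temperatures C–H arylation needs. The lactone forces a twisted aryl–pyranone bond into a seven-membered ring. The 3'-prenyl alkene is present during hot palladium catalysis. The later partial reduction must spare the pyranone carbonyl. The ring B half of A3 needs its own multi-step synthesis.
- Comparison: the chosen route never forms C2–C1' by coupling, so the steric problem does not arise, and every step before the ring enlargement is routine.

**Alternative 3:** Ring A is made last by cutting C4a–C5. Base would convert keto ester A5 into an extended dienolate whose pyranone carbon attacks the methyl ester, giving A6 after aromatisation.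
- For: it mirrors the polyketide origin, needs no ring A protection, and leaves only two acetals to remove. In protecting-group economy it is stronger than the chosen route.
- Against: ring A is the one part of 21 that can be bought complete (as 9). Ring B, both prenyl groups and the pyranone would all be invested before the uncertain step. A5 has several acidic sites, and the carbon that must react is part of a vinylogous ester, so O-acylation and base-induced opening of the pyranone compete. Attaching the side chain of A5 to the crowded pyranone is itself a multi-step task.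
- Comparison: the chosen strategy places its uncertain step mid-route on material reached by standard reactions, and keeps the alkenes out until afterwards.

Key step: step 10

## Route

**Step 1**
Reactants: 1 vanillin
Product: 2 3-methoxy-4-(methoxymethoxy)benzaldehyde
Conditions: MOMCl, i-Pr2NEt, CH2Cl2, 0 °C → rt
Reagents that add atoms: chloromethyl methyl ether, COCCl
Why: O-alkylation of the phenoxide by the α-chloro ether; this masks the oxygen that becomes O5' with an acetal that later survives amide base, alkoxide and palladium.

**Step 2**
Reactants: 2 3-methoxy-4-(methoxymethoxy)benzaldehyde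
Product: 4 3-methoxy-4-(methoxymethoxy)phenol, via aryl formate 3 (not isolated)
Conditions: mCPBA, CH2Cl2, 0 °C → rt; aq. NaHCO3 wash; then K2CO3 (cat.), MeOH, rt
Reagents that add atoms: 3-chloroperoxybenzoic acid, OOC(=O)c1cccc(Cl)c1
Why: Baeyer–Villiger oxidation of an electron-rich benzaldehyde, in which the alkoxy-substituted aryl group migrates in preference to hydride; methanolysis of formate 3 frees the phenol that becomes O2', now distinct from the masked O5'.

**Step 3**
Reactants: 4 3-methoxy-4-(methoxymethoxy)phenol
Product: 5 2-hydroxy-4-methoxy-5-(methoxymethoxy)benzaldehyde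
Conditions: MgCl2, Et3N, (CH2O)n, MeCN, reflux
Reagents that add atoms: paraformaldehyde (as formaldehyde), C=O
Why: Magnesium-mediated ortho-formylation of a phenol (Casnati–Skattebøl): the magnesium phenoxide delivers formaldehyde to an ortho carbon and a second formaldehyde oxidises the benzylic alkoxide. The open ortho position para to OMe should react, not the one wedged between OH and OMe.

**Step 4**
Reactants: 5 2-hydroxy-4-methoxy-5-(methoxymethoxy)benzaldehyde
Product: 6 3-bromo-2-hydroxy-4-methoxy-5-(methoxymethoxy)benzaldehyde
Conditions: NBS, DMF, 0 °C → rt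
Reagents that add atoms: N-bromosuccinimide, O=C1CCC(=O)N1Br
Why: Electrophilic aromatic bromination; the para position of the free phenol is blocked, so bromine should enter C3, which is ortho to OH and OMe and meta to the aldehyde, whereas C6 is ortho to the aldehyde and not activated by the phenol.

**Step 5**
Reactants: 6 3-bromo-2-hydroxy-4-methoxy-5-(methoxymethoxy)benzaldehyde
Product: 7 3-bromo-4-methoxy-2,5-bis(methoxymethoxy)benzaldehyde
Conditions: MOMCl, i-Pr2NEt, CH2Cl2, 0 → 40 °C
Reagents that add atoms: chloromethyl methyl ether, COCCl
Why: O-alkylation of the remaining chelated phenol; the small, reactive α-chloro ether tolerates the flanking bromine and formyl groups.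

**Step 6**
Reactants: 7 3-bromo-4-methoxy-2,5-bis(methoxymethoxy)benzaldehyde
Product: 8 [3-bromo-4-methoxy-2,5-bis(methoxymethoxy)phenyl]methanol
Conditions: NaBH4, MeOH, 0 °C
Reagents that add atoms: none
Why: Borohydride reduction of an aryl aldehyde; the aryl bromide and the acetals are inert.

**Step 7**
Reactants: 9 methyl 2,4,6-trihydroxybenzoate
Product: 10 methyl 2-hydroxy-4,6-bis(methoxymethoxy)benzoate
Conditions: MOMCl (2.2 equiv), i-Pr2NEt, CH2Cl2, 0 °C → rt
Reagents that add atoms: chloromethyl methyl ether, COCCl
Why: Selective O-alkylation: the 4-OH and one of the two equivalent ortho hydroxyls react, while the last hydroxyl is held in a hydrogen bond to the ester carbonyl and stays free, as is usual for 2,4,6-trihydroxyaryl carbonyl compounds.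

**Step 8**
Reactants: 8 [3-bromo-4-methoxy-2,5-bis(methoxymethoxy)phenyl]methanol; 10 methyl 2-hydroxy-4,6-bis(methoxymethoxy)benzoate
Product: 11 methyl 2-{[3-bromo-4-methoxy-2,5-bis(methoxymethoxy)phenyl]methoxy}-4,6-bis(methoxymethoxy)benzoate
Conditions: PPh3, DIAD, THF, 0 °C → rt
Reagents that add atoms: none
Why: Mitsunobu etherification of a primary benzylic alcohol with an acidic salicylate phenol; it forms the benzylic C–O bond without isolating an electron-rich benzyl halide.

**Step 9**
Reactants: 11 methyl 2-{[3-bromo-4-methoxy-2,5-bis(methoxymethoxy)phenyl]methoxy}-4,6-bis(methoxymethoxy)benzoate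
Product: 14 tert-butyl({2-[3-bromo-4-methoxy-2,5-bis(methoxymethoxy)phenyl]-4,6-bis(methoxymethoxy)-1-benzofuran-3-yl}oxy)dimethylsilane, via benzofuranone 12 (not isolated), via lithium enolate 13 (not isolated)
Conditions: LiN(i-Pr)2 (2.2 equiv), THF, −78 → −20 °C; then TBSCl, DMPU, −20 °C → rt
Reagents that add atoms: tert-butyldimethylsilyl chloride, CC(C)(C)[Si](C)(C)Cl
Why: Base-induced ring closure of an alkyl 2-(benzyloxy)benzoate, a Dieckmann-type acylation: the amide removes a benzylic proton, the carbanion adds 5-exo-trig to the ester, methoxide leaves to give 12, and loss of its acidic C2 proton gives the aromatic enolate 13, which is silylated on oxygen. A lithium amide is used instead of an alkyllithium so that the aryl bromide is untouched, and trapping in the same flask keeps the oxidisable benzofuranol from air.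

**Step 10**
Reactants: 14 tert-butyl({2-[3-bromo-4-methoxy-2,5-bis(methoxymethoxy)phenyl]-4,6-bis(methoxymethoxy)-1-benzofuran-3-yl}oxy)dimethylsilane; 15 bromoform
Product: 18 3,3'-dibromo-4'-methoxy-5,7,2',5'-tetrakis(methoxymethoxy)flavone, via dibromocyclopropane 16 (not isolated), via silyloxybenzopyrylium bromide 17 (not isolated)
Conditions: KOt-Bu (excess), toluene–pentane, −20 °C, slow addition of 15; then → rt
Reagents that add atoms: none
Why: Proposed new method: tert-butoxide effects α-elimination of HBr from 15, and the resulting electrophilic singlet carbene adds in a concerted [2+1] step to the C2=C3 bond of the benzofuran, the most electron-rich π bond present because O1, the silyloxy oxygen and ring A all donate into it, giving the fused dibromocyclopropane 16. Loss of the bromide endo to the five-membered ring is concerted with disrotatory two-electron electrocyclic opening of the cyclopropane bond shared with the furan, pushed by the lone pairs on O1 and on the silyloxy oxygen, and gives the 3-bromo-4-silyloxybenzopyrylium bromide 17. Transfer of the silyl group to tert-butoxide then reveals the C4 carbonyl of 18. Ring C is therefore formed by enlargement of the furan and not by a cyclisation: C2–C3 and C3–C4 are made in the carbene addition and the former C2–C4 bond is the one that breaks. The closest known reactions are the dihalocarbene ring expansion of cyclic silyl enol ethers to 2-halocycloalkenones and the Ciamician–Dennstedt-type expansion of indoles and benzofurans; a 3-silyloxybenzofuran combines the two substrate types and has not been shown to react this way. No stereocentre is set, since the two centres of racemic 16 are destroyed on opening. The step needs chemoselectivity for the enol ether over the arenes and over attack at silicon: both prenyl alkenes are deferred, alkoxy-arenes are poor carbene acceptors, and the tert-butyldimethylsilyl group should resist tert-butoxide at −20 °C long enough for the carbene to add.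

**Step 11**
Reactants: 18 3,3'-dibromo-4'-methoxy-5,7,2',5'-tetrakis(methoxymethoxy)flavone; 19 prenylboronic acid pinacol ester (excess)
Product: 20 4'-methoxy-5,7,2',5'-tetrakis(methoxymethoxy)-3,3'-bis(3-methylbut-2-enyl)flavone
Conditions: Pd(OAc)2, t-BuXPhos (2-di-tert-butylphosphino-2',4',6'-triisopropylbiphenyl), K3PO4 (aq), THF, 50 °C
Reagents that add atoms: none
Why: Twofold Suzuki–Miyaura coupling: zerovalent palladium inserts into the C3–Br bond of the bromo-enone and into the aryl C3'–Br bond, and the bulky di-tert-butylbiarylphosphine is chosen to let the allylpalladium intermediate settle as the less hindered primary σ-prenyl form before reductive elimination, which should give the linear prenyl groups. Phosphate is the base because hydroxide would open the pyranone.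

**Step 12**
Reactants: 20 4'-methoxy-5,7,2',5'-tetrakis(methoxymethoxy)-3,3'-bis(3-methylbut-2-enyl)flavone
Product: 21 heteroartonin A
Conditions: HCl (3 M aq), MeOH, 45 °C
Reagents that add atoms: none
Why: Acid-catalysed acetal exchange should remove the four MOM ethers as dimethoxymethane; dilute acid at moderate temperature is chosen so that the prenyl alkenes are not protonated, as is common practice for MOM-protected prenylated flavonoids.

## Compound list

1 | vanillin (4-hydroxy-3-methoxybenzaldehyde) | COc1cc(C=O)ccc1O | starting material
2 | 3-methoxy-4-(methoxymethoxy)benzaldehyde | COCOc1ccc(C=O)cc1OC | intermediate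
3 | 3-methoxy-4-(methoxymethoxy)phenyl formate | COCOc1ccc(OC=O)cc1OC | intermediate (not isolated)
4 | 3-methoxy-4-(methoxymethoxy)phenol | COCOc1ccc(O)cc1OC | intermediate
5 | 2-hydroxy-4-methoxy-5-(methoxymethoxy)benzaldehyde | COCOc1cc(C=O)c(O)cc1OC | intermediate
6 | 3-bromo-2-hydroxy-4-methoxy-5-(methoxymethoxy)benzaldehyde | COCOc1cc(C=O)c(O)c(Br)c1OC | intermediate
7 | 3-bromo-4-methoxy-2,5-bis(methoxymethoxy)benzaldehyde | COCOc1cc(C=O)c(OCOC)c(Br)c1OC | intermediate
8 | [3-bromo-4-methoxy-2,5-bis(methoxymethoxy)phenyl]methanol | COCOc1cc(CO)c(OCOC)c(Br)c1OC | intermediate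
9 | methyl 2,4,6-trihydroxybenzoate | COC(=O)c1c(O)cc(O)cc1O | starting material
10 | methyl 2-hydroxy-4,6-bis(methoxymethoxy)benzoate | COC(=O)c1c(O)cc(OCOC)cc1OCOC | intermediate
11 | methyl 2-{[3-bromo-4-methoxy-2,5-bis(methoxymethoxy)phenyl]methoxy}-4,6-bis(methoxymethoxy)benzoate | COC(=O)c1c(OCc2cc(OCOC)c(OC)c(Br)c2OCOC)cc(OCOC)cc1OCOC | intermediate
12 | 2-[3-bromo-4-methoxy-2,5-bis(methoxymethoxy)phenyl]-4,6-bis(methoxymethoxy)-1-benzofuran-3(2H)-one (racemic) | O=C1C(c2cc(OCOC)c(OC)c(Br)c2OCOC)Oc2cc(OCOC)cc(OCOC)c12 | intermediate (not isolated)
13 | lithium 2-[3-bromo-4-methoxy-2,5-bis(methoxymethoxy)phenyl]-4,6-bis(methoxymethoxy)-1-benzofuran-3-olate | [Li+].[O-]c1c(-c2cc(OCOC)c(OC)c(Br)c2OCOC)oc2cc(OCOC)cc(OCOC)c12 | intermediate (not isolated)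
14 | tert-butyl({2-[3-bromo-4-methoxy-2,5-bis(methoxymethoxy)phenyl]-4,6-bis(methoxymethoxy)-1-benzofuran-3-yl}oxy)dimethylsilane | CC(C)(C)[Si](C)(C)Oc1c(-c2cc(OCOC)c(OC)c(Br)c2OCOC)oc2cc(OCOC)cc(OCOC)c12 | intermediate
15 | bromoform | BrC(Br)Br | starting material
16 | 1,1-dibromo-1a-[3-bromo-4-methoxy-2,5-bis(methoxymethoxy)phenyl]-6b-(tert-butyldimethylsilyloxy)-4,6-bis(methoxymethoxy)-1a,6b-dihydro-1H-cyclopropa[b][1]benzofuran (racemic, ring fusion necessarily cis) | CC(C)(C)[Si](C)(C)OC12c3c(OCOC)cc(OCOC)cc3OC1(c1cc(OCOC)c(OC)c(Br)c1OCOC)C2(Br)Br | intermediate (not isolated)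
17 | 3-bromo-2-[3-bromo-4-methoxy-2,5-bis(methoxymethoxy)phenyl]-4-(tert-butyldimethylsilyloxy)-5,7-bis(methoxymethoxy)chromenylium bromide | CC(C)(C)[Si](C)(C)Oc1c(Br)c(-c2cc(OCOC)c(OC)c(Br)c2OCOC)[o+]c2cc(OCOC)cc(OCOC)c12.[Br-] | intermediate (not isolated)
18 | 3,3'-dibromo-4'-methoxy-5,7,2',5'-tetrakis(methoxymethoxy)flavone | O=c1c(Br)c(-c2cc(OCOC)c(OC)c(Br)c2OCOC)oc2cc(OCOC)cc(OCOC)c12 | intermediate
19 | prenylboronic acid pinacol ester | CC(C)=CCB1OC(C)(C)C(C)(C)O1 | starting material
20 | 4'-methoxy-5,7,2',5'-tetrakis(methoxymethoxy)-3,3'-bis(3-methylbut-2-enyl)flavone | O=c1c(CC=C(C)C)c(-c2cc(OCOC)c(OC)c(CC=C(C)C)c2OCOC)oc2cc(OCOC)cc(OCOC)c12 | intermediate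
21 | heteroartonin A | COc1c(O)cc(-c2oc3cc(O)cc(O)c3c(=O)c2CC=C(C)C)c(O)c1CC=C(C)C | target

## Step count and least certain steps

Total: 12 steps. Longest linear sequence: 11 steps (steps 1–6 and 8–12, from vanillin).

**Step 10 (key step, proposed new method).** Most likely failure: the silyl group is lost to tert-butoxide before the carbene adds, so that the freed enolate is C-dibromomethylated at C2 in a Reimer–Tiemann manner instead of being ring-enlarged. Alternatively, cyclopropanation of the crowded tetrasubstituted bond is slow and the carbene decomposes.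

Fallback, by known chemistry, from aldehyde 7 to compound 20: ring C is built by halocyclisation of an alkynone. The Ohira–Bestmann reagent (K2CO3, MeOH) converts 7 into 3-bromo-1-ethynyl-4-methoxy-2,5-bis(methoxymethoxy)benzene F1. Its alkynylmagnesium derivative (EtMgBr, THF) is added to 2,4,6-tris(methoxymethoxy)benzaldehyde F2 to give 3-[3-bromo-4-methoxy-2,5-bis(methoxymethoxy)phenyl]-1-[2,4,6-tris(methoxymethoxy)phenyl]prop-2-yn-1-ol F3. MnO2 oxidises F3 to 3-[3-bromo-4-methoxy-2,5-bis(methoxymethoxy)phenyl]-1-[2,4,6-tris(methoxymethoxy)phenyl]prop-2-yn-1-one F4. ICl in CH2Cl2 at −78 °C then induces 6-endo attack of an ortho acetal oxygen on the activated alkyne, with loss of that MOM group, to give 3'-bromo-3-iodo-4'-methoxy-5,7,2',5'-tetrakis(methoxymethoxy)flavone F5. F5 takes the place of 18 in step 11 and the route is rejoined at 20.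

**Step 9.** Most likely failure: removal of the benzylic proton from the electron-rich ring B ether is slow, so that amide attack at the ester or ring metalation next to an acetal competes; air oxidation of the enolate at C2 before silylation is a second risk.

Fallback, from phenol 4 to compound 12: the C2–C1' bond is made by ketone α-arylation. NIS iodinates 4 para to OMe to give 2-iodo-5-methoxy-4-(methoxymethoxy)phenol F6. NBS then brominates between OH and OMe to give 2-bromo-6-iodo-3-methoxy-4-(methoxymethoxy)phenol F7. MOMCl and i-Pr2NEt give 3-bromo-1-iodo-4-methoxy-2,5-bis(methoxymethoxy)benzene F8. Palladium-catalysed α-arylation of 4,6-bis(methoxymethoxy)-1-benzofuran-3(2H)-one F9 with F8 (Pd(OAc)2, XPhos, NaOt-Bu, toluene) should occur at the C–I bond and give 12. Compound 12 is silylated in the same flask to 14 as in step 9.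

**Step 11.** Most likely failure: allylic transposition at palladium attaches 1,1-dimethylallyl groups, or coupling at the doubly ortho-substituted C3' bromide is incomplete.

Fallback, from 18 to 20: twofold Suzuki–Miyaura coupling of 18 with allylboronic acid pinacol ester, for which no regiochemical question exists, gives 3,3'-diallyl-4'-methoxy-5,7,2',5'-tetrakis(methoxymethoxy)flavone F10. Cross-metathesis of F10 with 2-methylbut-2-ene under second-generation Grubbs catalyst converts both allyl groups into prenyl groups and gives 20.

**Step 12.** Most likely failure: protonation of a prenyl alkene and capture of the cation by the neighbouring phenol (chroman formation at the 2'-OH/3'-prenyl pair) or by solvent.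

Fallback, from 18 to 21: the protecting groups are exchanged before any alkene is present. HCl in MeOH converts 18 into 3,3'-dibromo-5,7,2',5'-tetrahydroxy-4'-methoxyflavone F11. Ac2O, pyridine and DMAP give 3,3'-dibromo-4'-methoxyflavone-5,7,2',5'-tetrayl tetraacetate F12. Stille coupling with tributyl(3-methylbut-2-enyl)stannane (Pd(PPh3)4, DMF, 90 °C, neutral) gives 4'-methoxy-3,3'-bis(3-methylbut-2-enyl)flavone-5,7,2',5'-tetrayl tetraacetate F13. K2CO3 in MeOH at rt then removes the acetates to give 21 without acid.

## Further compounds

F1 | step 10 | 3-bromo-1-ethynyl-4-methoxy-2,5-bis(methoxymethoxy)benzene | C#Cc1cc(OCOC)c(OC)c(Br)c1OCOC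
F2 | step 10 | 2,4,6-tris(methoxymethoxy)benzaldehyde | COCOc1cc(OCOC)c(C=O)c(OCOC)c1
F3 | step 10 | 3-[3-bromo-4-methoxy-2,5-bis(methoxymethoxy)phenyl]-1-[2,4,6-tris(methoxymethoxy)phenyl]prop-2-yn-1-ol (racemic) | COCOc1cc(OCOC)c(C(O)C#Cc2cc(OCOC)c(OC)c(Br)c2OCOC)c(OCOC)c1
F4 | step 10 | 3-[3-bromo-4-methoxy-2,5-bis(methoxymethoxy)phenyl]-1-[2,4,6-tris(methoxymethoxy)phenyl]prop-2-yn-1-one | COCOc1cc(OCOC)c(C(=O)C#Cc2cc(OCOC)c(OC)c(Br)c2OCOC)c(OCOC)c1
F5 | step 10 | 3'-bromo-3-iodo-4'-methoxy-5,7,2',5'-tetrakis(methoxymethoxy)flavone | O=c1c(I)c(-c2cc(OCOC)c(OC)c(Br)c2OCOC)oc2cc(OCOC)cc(OCOC)c12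
F6 | step 9 | 2-iodo-5-methoxy-4-(methoxymethoxy)phenol | COCOc1cc(I)c(O)cc1OC
F7 | step 9 | 2-bromo-6-iodo-3-methoxy-4-(methoxymethoxy)phenol | COCOc1cc(I)c(O)c(Br)c1OC
F8 | step 9 | 3-bromo-1-iodo-4-methoxy-2,5-bis(methoxymethoxy)benzene | COCOc1cc(I)c(OCOC)c(Br)c1OC
F9 | step 9 | 4,6-bis(methoxymethoxy)-1-benzofuran-3(2H)-one | O=C1COc2cc(OCOC)cc(OCOC)c12
F10 | step 11 | 3,3'-diallyl-4'-methoxy-5,7,2',5'-tetrakis(methoxymethoxy)flavone | O=c1c(CC=C)c(-c2cc(OCOC)c(OC)c(CC=C)c2OCOC)oc2cc(OCOC)cc(OCOC)c12
F11 | step 12 | 3,3'-dibromo-5,7,2',5'-tetrahydroxy-4'-methoxyflavone | O=c1c(Br)c(-c2cc(O)c(OC)c(Br)c2O)oc2cc(O)cc(O)c12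
F12 | step 12 | 3,3'-dibromo-4'-methoxyflavone-5,7,2',5'-tetrayl tetraacetate | O=c1c(Br)c(-c2cc(OC(C)=O)c(OC)c(Br)c2OC(C)=O)oc2cc(OC(C)=O)cc(OC(C)=O)c12
F13 | step 12 | 4'-methoxy-3,3'-bis(3-methylbut-2-enyl)flavone-5,7,2',5'-tetrayl tetraacetate | O=c1c(CC=C(C)C)c(-c2cc(OC(C)=O)c(OC)c(CC=C(C)C)c2OC(C)=O)oc2cc(OC(C)=O)cc(OC(C)=O)c12
A1 | alternative 1 | 4-(3,3-diethoxyprop-1-ynyl)-4-hydroxy-3-methoxy-2-(3-methylbut-2-enyl)cyclobut-2-en-1-one (racemic) | O=C1C(CC=C(C)C)=C(OC)C1(O)C#CC(OCC)OCC
A2 | alternative 1 | 5-(diethoxymethyl)-2-methoxy-3-(3-methylbut-2-enyl)-1,4-benzoquinone | CCOC(OCC)C1=CC(=O)C(OC)=C(CC=C(C)C)C1=O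
A3 | alternative 2 | 2-bromo-5-methoxy-4-(methoxymethoxy)-6-(3-methylbut-2-enyl)phenyl [5,7-bis(methoxymethoxy)-4-oxo-4H-chromen-3-yl]acetate | O=C(Cc1coc2cc(OCOC)cc(OCOC)c2c1=O)Oc1c(Br)cc(OCOC)c(OC)c1CC=C(C)C
A4 | alternative 2 | seven-membered lactone bridging C3 and O2' of the protected 2-arylchromone | O=C1Cc2c(oc3cc(OCOC)cc(OCOC)c3c2=O)-c2cc(OCOC)c(OC)c(CC=C(C)C)c2O1
A5 | alternative 3 | methyl 4-{6-[4-methoxy-2,5-bis(methoxymethoxy)-3-(3-methylbut-2-enyl)phenyl]-5-(3-methylbut-2-enyl)-4-oxo-4H-pyran-2-yl}-3-oxobutanoate | COC(=O)CC(=O)Cc1cc(=O)c(CC=C(C)C)c(-c2cc(OCOC)c(OC)c(CC=C(C)C)c2OCOC)o1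
A6 | alternative 3 | 2',5'-bis-O-methoxymethyl heteroartonin A | O=c1c(CC=C(C)C)c(-c2cc(OCOC)c(OC)c(CC=C(C)C)c2OCOC)oc2cc(O)cc(O)c12
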